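(Readings and results come from a simulation for substances that don't exist; noise was put on by code.)

Leave this flask alone.

| flask | substrate | reagent | catalyst | remark | time |
|---|---|---|---|---|---|
| noon | 1.5 M | 1.95 M | 1.5 mM | the very flask that is asked about, followed so far |  |
| flask | 1.5 M | 1.95 M | 1.5 mM |  | 2.0 min |

noon run (percent of the substrate charged)

| time / s | isomer of the product A / % | target / % | substrate / % |
|---|---|---|---|
| 10.0 | 15.3 | 34.0 | 41.3 |
| 15.0 | 17.2 | 39.6 | 32.8 |
| 25.0 | 18.1 | 45.7 | 27.0 |
| 40.0 | 18.7 | 47.8 | 23.4 |
| 50.0 | 20.4 | 47.0 | 22.1 |
| 60.0 | 20.4 | 45.9 | 20.9 |

(each reading ± 1 percentage point)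

- in percentages every species weighs as the substrate in it: one idle adduct counts as two
- for target the idle adduct is counted in
- what may be going on: substrate + reagent <-> target; substrate + reagent <-> isomer of the product A; target + catalyst <-> isomer of the product A + catalyst; substrate + target <-> idle adduct; target + catalyst <-> isomer of the product B + catalyst
- in an amount of target, one idle adduct counts as one target

1. share of isomer of the product A in isomer of the product A plus target at 0.30 s
2. share of isomer of the product A in isomer of the product A plus target at 6.0 s
3. share of isomer of the product A in isomer of the product A plus target at 2.0 min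

- At 60.0 s of the noon run this flask holds 20.9% substrate, 45.9% target and 20.4% isomer of the product A.
- Late in the noon run substrate lost 1.2 percentage points in 10.0 s, less than the 8.5 points it lost in 5.00 s early on, so you should find the flask close to its end state.
- Summing the six readings gives 29.7% for the split, the share of isomer of the product A in that isomer plus target, which is the selectivity you care about.
- Single readings of the split lie from 28.1% to 31.0% while substrate falls to half, and with 1 point of scatter on each reading I see no trend.
- So my reckoning is 29.7% at 0.30 s, 6.0 s and 2.0 min, the earliest time being an extrapolation, and you need not stop the flask at another time for a better split.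
- The forecast says 29%, 30% and 33%; it parts from my flat line at the end, where it expects “a slight rise”.

The flask gives 29.8%, 29.9% and 29.0%.

    substrate + reagent ⇌ target (K = 2.30 M⁻¹, k = 0.0398 M⁻¹ s⁻¹)
    substrate + reagent ⇌ isomer of the product A (K = 1.09 M⁻¹, k = 0.0169 M⁻¹ s⁻¹)
    target + catalyst ⇌ isomer of the product A + catalyst, rate k3*[catalyst]*[target] forward; the back reaction follows from the equilibrium constant (k = 0.739 M⁻¹ s⁻¹)
    substrate + target ⇌ idle adduct, settled at all times (K = 0.574 M⁻¹)
    target + catalyst ⇌ isomer of the product B + catalyst, rate k5*[catalyst]*[target] forward; the back reaction follows from the equilibrium constant (K = 0.111, k = 8.54 M⁻¹ s⁻¹)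

- The split of 29.7% stands 0.7 points from this flask at 2.0 min, where the share ends lower than at 6.0 s. The neighbouring flask is charged with 0.0060 M of catalyst, 4.00 times the 1.5 mM here, with the other charges and the time held. The same reckoning carries 29.7% over to it for the three asked times. That neighbour gives 29.9%, 30.3% and 28.8%, and it ends with 19.5% isomer of the product A and 4.54% isomer of the product B.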